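The numbers in the tables were generated by integration for substances that don't exist, noise included.

0.333 of the substrate lost stands as bis adduct in Thursday's flask at 2.50 h. I call this reading the bis share: bis adduct per substrate lost, both as fractions of the charge.

| flask | substrate | reagent | scavenger | remark | time |
|---|---|---|---|---|---|
| Monday's | 0.61 M (fed, over 10 min) | 0.71 equiv | 0.30 equiv | run made earlier; the fed solution adds 0.10 times the starting volume |  |
| Friday's | 0.61 M (fed, over 10 min) | 1.6 equiv | 0.30 equiv | run made earlier; the fed solution adds 0.10 times the starting volume |  |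
| Thursday's | 0.61 M (fed, over 10 min) | 3.5 equiv | 0.30 equiv | run made earlier; the fed solution adds 0.10 times the starting volume |  |
| grey | 0.61 M (fed, over 10 min) | 0.800 equiv | 0.300 equiv | the fed solution adds 0.10 times the starting volume | 5.0 h |
| green | 0.61 M (fed, over 10 min) | 1.50 equiv | 0.300 equiv | the fed solution adds 0.10 times the starting volume | 5.0 h |
| blue | 0.61 M (fed, over 10 min) | 4.00 equiv | 0.300 equiv | the fed solution adds 0.10 times the starting volume | 5.0 h |

- Monday's (time / h: bis adduct / %, substrate / %): 0.200: 4, 97; 0.417: 2, 94; 0.667: 1, 97; 1.33: 0, 91; 2.50: 2, 86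
- Friday's (time / h: bis adduct / %, substrate / %): 0.200: 0, 99; 0.667: 0, 92; 1.33: 3, 82; 2.00: 3, 75; 2.50: 8, 75
- Thursday's (time / h: bis adduct / %, substrate / %): 0.200: 0, 96; 0.417: 3, 88; 0.667: 3, 82; 1.33: 11, 71; 2.50: 14, 58

(readings scatter by 1.5 percentage points)

- amounts are per litre of the starting volume; all of the dose is in the solution fed

- final bis adduct, as a percentage of the substrate charged, for each flask in turn (grey, green, blue)

To use the share I need the substrate lost at 5.0 h. I take substrate loss as first order in reagent and, with the reagent held steady, pseudo-first-order in substrate, and I call ln(charge over what is left) its exposure. Thursday's flask reaches 0.545 at 2.50 h. Blue carries 1.14 times Thursday's reagent. If the reagent held steady, exposure would scale with reagent and time, and blue would reach 23.7 % bis adduct.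

That steadiness is the weak link. Thursday's exposure grows at 0.258 h⁻¹ up to 1.33 h, then at 0.173 h⁻¹, which is slower. From these scattered readings I take a sag of 0.671. So I let the rate sag once more over the second stretch. Exposure at 5.0 h is then 1.53 times that at 2.50 h, blue reaches 0.954, and blue's bis adduct comes to 20.5 %. The same steps, with Friday's share, give green 10.8 %. With Monday's share they give grey 3.28 %. Monday's reading is 2 % with a scatter of 1.5 percentage points, so grey is loose.

The forecast gives 3.5 %, 12 % and 37 % and calls blue “the least certain”; its blue is higher than mine.

The flasks give 5.33 % for grey, 10.1 % for green and 18.6 % for blue.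

    2 reagent → homo dimer (k = 5.00 × 10⁻⁵ M⁻¹ s⁻¹)
    reagent + bis adduct ⇌ triple product + released group (K = 8.00, k = 1.20 × 10⁻⁴ M⁻¹ s⁻¹)
    scavenger + released group → scavenged by-product (k = 0.00200 M⁻¹ s⁻¹)
    substrate + reagent → mono adduct + released group (k = 6.20 × 10⁻⁵ M⁻¹ s⁻¹)
    reagent + released group ⇌ idle adduct, settled at all times (K = 0.230 M⁻¹)
    reagent + mono adduct → bis adduct + released group (k = 1.40 × 10⁻⁴ M⁻¹ s⁻¹)

The bis share comes out at 0.343 in blue and 0.287 in green. Blue lost 54.2 % of its substrate, less than the 61.5 % I reckoned, so blue's rate sagged deeper than my one further step. In green, part of the reason why the bis adduct stands where it does is the reagent's passing into homo dimer, together with the time allowed. Without that step, green holds 15.5 % bis adduct instead of 10.1 %. Left until 50.0 h, green holds 20.3 %.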